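**Plan**

- Retrosynthesis: both β,γ-unsaturated ketones are cut at C(=O)–CH2(allyl), at the carbinol level. This gives a prenyl nucleophile, an (E)-aryl-methylbutenyl nucleophile and a cis-1,2-dimethylcyclopentane with an aldehyde-level carbon on C1 and a CH2CHO arm on C2 (ring numbering: C1 carries the acyl group, C2 the keto chain, C3–C5 are CH2).
- The CH2CHO arm is shortened by one carbon (Arndt–Eistert) to a meso cis-anhydride. The ring is then cut at C4–C5 and C3–C4, removing C4 as CH2. What remains is a cyclobutene whose strained C=C, held between the quaternary carbons C1 and C2, is the feature that takes up the carbon; it goes back to 2,3-dimethylmaleic anhydride and acetylene.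
- Forward: four-membered ring by [2+2] photocycloaddition, three-membered ring by CH2 transfer (a bicyclo[2.1.0]pentane anhydride), five-membered ring by hydrogenolysis of the central bond. Then desymmetrisation, homologation, side chain 1 (aryl fragment), side chain 2 (prenyl), double oxidation, desilylation.
- Stereochemistry: the cis relation of the two quaternary carbons comes from the suprafacial [2+2] on the cyclic alkene, the absolute configuration from alkaloid-mediated methanolysis of the meso anhydride, and the E alkene from SN2' opening of isoprene monoxide.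

Key step: step 2

Assumption: pinacol (2-methylbut-3-en-2-yl)boronate, the tertiary allylboronate of step 16, is taken as a purchasable reagent.

**Route**

Step 1
Reactants: 1 2,3-dimethylmaleic anhydride; 2 acetylene
Product: 3 cis-1,5-dimethyl-3-oxabicyclo[3.2.0]hept-6-ene-2,4-dione (meso; cis-1,2-dimethylcyclobut-3-ene-1,2-dicarboxylic anhydride)
Conditions: hν (Pyrex, >300 nm), benzophenone (sensitiser), acetone saturated with acetylene, −70 °C
Reagents that add atoms: none
Why: Triplet-sensitised [2+2] photocycloaddition of a maleic anhydride to acetylene; both new bonds form on the same face of the ring-locked Z alkene, so the two quaternary carbons are created with the methyl groups cis (meso product), and excess acetylene at low temperature should suppress photodimerisation of 1.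

Step 2
Reactants: 3 cis-1,5-dimethyl-3-oxabicyclo[3.2.0]hept-6-ene-2,4-dione
Product: 4 meso 1,5-dimethyl-3-oxatricyclo[3.3.0.0(6,8)]octane-2,4-dione (bicyclo[2.1.0]pentane whose C2 and C3 carry the methyl groups and the cis-fused anhydride; cyclopropane CH2 and anhydride on the same face of the four-membered ring)
Conditions: CH2N2 (excess), Pd(OAc)2 (3 mol %), Et2O/CH2Cl2, 0 °C
Reagents that add atoms: diazomethane, C=[N+]=[N-]
Why: Pd(OAc)2 is reduced by diazomethane to zerovalent palladium, which binds the strained cis-disubstituted C6=C7 bond of the cyclobutene and, through a palladium carbene (or a palladacyclobutane), delivers CH2 to both alkene carbons in one syn event, so that the cyclopentane bonds C4–C5 and C3–C4 of the target are made together. The closest known reaction type is the Pd(OAc)2-catalysed cyclopropanation of strained cycloalkenes with diazomethane (norbornenes, and cyclobutenes to bicyclo[2.1.0]pentanes). The ring that closes is the three-membered ring, by a [2+1] addition across the double bond; with it the five-carbon perimeter C1–C2–C3–C4–C5 of the target ring is complete and only the zero-atom bridge C3–C5 remains to be cut in step 3. The two new CH stereocentres are set by the face of attack, expected on the face away from the two methyl groups, but both become CH2 in step 3, so the epimer from the other face converges. The selectivity needed is reaction at C=C in preference to the anhydride carbonyls and clean mono-addition; the ring strain of the cyclobutene, the single alkene and the absence of O–H or enolisable C–H bonds secure it.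

Step 3
Reactants: 4 meso 1,5-dimethyl-3-oxatricyclo[3.3.0.0(6,8)]octane-2,4-dione
Product: 5 cis-1,5-dimethyl-3-oxabicyclo[3.3.0]octane-2,4-dione (meso; cis-1,2-dimethylcyclopentane-1,2-dicarboxylic anhydride)
Conditions: H2 (1 atm), Pd/C, EtOAc, 23 °C
Reagents that add atoms: none
Why: Hydrogenolysis of the central, most strained C–C bond of the bicyclo[2.1.0]pentane turns the two CH carbons into CH2 and leaves the cyclopentane, while the anhydride and the quaternary carbons are untouched and the product stays meso.

Step 4
Reactants: 5 cis-1,5-dimethyl-3-oxabicyclo[3.3.0]octane-2,4-dione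
Product: 6 (1S,2R)-2-(methoxycarbonyl)-1,2-dimethylcyclopentane-1-carboxylic acid
Conditions: quinine (1.1 equiv), MeOH (3 equiv), toluene, −50 °C; aq. HCl work-up
Reagents that add atoms: methanol, CO
Why: Cinchona-alkaloid-mediated (general-base) methanolysis of a meso anhydride distinguishes the two enantiotopic carbonyl groups, so the absolute configuration of both quaternary carbons is fixed without making or breaking a bond at either; quinine is expected to leave the acid on the carbon that becomes C2, and quinidine is the switch if a correlation shows the opposite sense.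

Step 5
Reactants: 6 (1S,2R)-2-(methoxycarbonyl)-1,2-dimethylcyclopentane-1-carboxylic acid
Product: 8 methyl (1R,2S)-2-(2-diazoacetyl)-1,2-dimethylcyclopentane-1-carboxylate, via acid chloride 7 (not isolated)
Conditions: (COCl)2, DMF (cat.), CH2Cl2, 0 to 23 °C; then CH2N2, Et3N, Et2O, 0 °C
Reagents that add atoms: diazomethane, C=[N+]=[N-]
Why: First stage of the Arndt–Eistert homologation: the acid chloride has no α-hydrogen, so acylation of diazomethane in the presence of Et3N should give the α-diazoketone without ketene formation, and no stereocentre is touched.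

Step 6
Reactants: 8 methyl (1R,2S)-2-(2-diazoacetyl)-1,2-dimethylcyclopentane-1-carboxylate
Product: 10 methyl (1R,2R)-2-{2-[methoxy(methyl)amino]-2-oxoethyl}-1,2-dimethylcyclopentane-1-carboxylate, via ketene 9 (not isolated)
Conditions: PhCO2Ag (10 mol %), Et3N, MeNHOMe·HCl, THF, −20 to 23 °C, dark
Reagents that add atoms: N,O-dimethylhydroxylamine (used as hydrochloride), CNOC
Why: Wolff rearrangement: silver-promoted loss of N2 and 1,2-shift of the quaternary ring carbon with retention of configuration give the ketene, which is trapped by the hydroxylamine as the Weinreb amide, so the arm on C2 is lengthened by one carbon.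

Step 7
Reactants: 10 methyl (1R,2R)-2-{2-[methoxy(methyl)amino]-2-oxoethyl}-1,2-dimethylcyclopentane-1-carboxylate
Product: 11 methyl (1R,2R)-1,2-dimethyl-2-(2-oxoethyl)cyclopentane-1-carboxylate
Conditions: i-Bu2AlH (1.3 equiv), THF, −78 °C
Reagents that add atoms: none
Why: The Weinreb amide is reduced through its stable chelated aluminium hemiaminal to the aldehyde, while the methyl ester on the quaternary carbon is too hindered to react at −78 °C.

Step 8
Reactants: 12 4-hydroxy-3-methylbenzaldehyde
Product: 13 3-bromo-4-hydroxy-5-methylbenzaldehyde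
Conditions: Br2, AcOH, 23 °C
Reagents that add atoms: bromine, BrBr
Why: Electrophilic aromatic bromination is directed by the hydroxyl group to its only free ortho position, which is also meta to the formyl group.

Step 9
Reactants: 13 3-bromo-4-hydroxy-5-methylbenzaldehyde
Product: 14 3-bromo-4-methoxy-5-methylbenzaldehyde
Conditions: MeI, K2CO3, DMF, 23 °C
Reagents that add atoms: iodomethane, CI
Why: Williamson O-methylation of the phenoxide, the only nucleophile present.

Step 10
Reactants: 14 3-bromo-4-methoxy-5-methylbenzaldehyde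
Product: 16 3-bromo-4-methoxy-5-methylphenol, via aryl formate 15 (not isolated)
Conditions: mCPBA, CH2Cl2, 23 °C; then K2CO3 (cat.), MeOH, 23 °C
Reagents that add atoms: 3-chloroperoxybenzoic acid (mCPBA), OOC(=O)c1cccc(Cl)c1
Why: Baeyer–Villiger oxidation with migration of the electron-rich aryl group gives the aryl formate, which methanolysis cleaves to the phenol, placing the free oxygen para to the methoxy group.

Step 11
Reactants: 16 3-bromo-4-methoxy-5-methylphenol
Product: 17 (3-bromo-4-methoxy-5-methylphenoxy)tri(propan-2-yl)silane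
Conditions: i-Pr3SiCl, imidazole, DMF, 23 °C
Reagents that add atoms: chlorotri(propan-2-yl)silane, CC(C)[Si](Cl)(C(C)C)C(C)C
Why: Silylation gives a bulky aryl silyl ether that should survive the organometallic and hydride steps and is removed by fluoride at the end.

Step 12
Reactants: 17 (3-bromo-4-methoxy-5-methylphenoxy)tri(propan-2-yl)silane; 18 2-methyl-2-vinyloxirane (isoprene monoxide, racemic)
Product: 20 (2E)-4-{2-methoxy-3-methyl-5-[tri(propan-2-yl)silyloxy]phenyl}-2-methylbut-2-en-1-ol, via arylmagnesium bromide 19 (not isolated)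
Conditions: Mg, THF, 50 °C; then CuI (10 mol %), 18, THF, −30 °C
Reagents that add atoms: none
Why: Copper-catalysed SN2' opening of the vinyl oxirane by the aryl Grignard reagent places the aryl group on the terminal vinyl carbon and gives the trisubstituted allylic alcohol, the E isomer being favoured through the s-trans conformer of the vinyl oxirane.

Step 13
Reactants: 20 (2E)-4-{2-methoxy-3-methyl-5-[tri(propan-2-yl)silyloxy]phenyl}-2-methylbut-2-en-1-ol
Product: 22 {3-[(2E)-4-chloro-3-methylbut-2-en-1-yl]-4-methoxy-5-methylphenoxy}tri(propan-2-yl)silane, via allylic mesylate 21 (not isolated)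
Conditions: MsCl, Et3N, CH2Cl2, −40 °C; then LiCl, THF, 0 °C
Reagents that add atoms: lithium chloride, [Li+].[Cl-]
Why: Mesylation and chloride displacement at the primary allylic carbon (SN2) should give the allylic chloride without allylic transposition or loss of the E geometry.

Step 14
Reactants: 22 {3-[(2E)-4-chloro-3-methylbut-2-en-1-yl]-4-methoxy-5-methylphenoxy}tri(propan-2-yl)silane; 11 methyl (1R,2R)-1,2-dimethyl-2-(2-oxoethyl)cyclopentane-1-carboxylate
Product: 24 methyl (1R,2R)-2-[(4E)-2-hydroxy-6-{2-methoxy-3-methyl-5-[tri(propan-2-yl)silyloxy]phenyl}-4-methylhex-4-en-1-yl]-1,2-dimethylcyclopentane-1-carboxylate (both carbinol epimers), via allylbarium chloride 23 (not isolated)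
Conditions: BaI2, Li, biphenyl, THF, 23 °C (activated zerovalent barium); 22, −78 °C; then 11, −78 °C; aq. NH4Cl at −78 °C
Reagents that add atoms: none
Why: Allylbarium reagents generated at −78 °C add to aldehydes at their less substituted (α) carbon with retention of the double-bond geometry, so the linear E homoallylic alcohol should form; the hindered ester does not react, and the new carbinol centre is removed later by oxidation.

Step 15
Reactants: 24 methyl (1R,2R)-2-[(4E)-2-hydroxy-6-{aryl}-4-methylhex-4-en-1-yl]-1,2-dimethylcyclopentane-1-carboxylate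
Product: 25 (4aR,7aR)-3-[(2E)-4-{2-methoxy-3-methyl-5-[tri(propan-2-yl)silyloxy]phenyl}-2-methylbut-2-en-1-yl]-4a,7a-dimethyloctahydrocyclopenta[c]pyran-1-ol (lactol; epimers at C1 and C3)
Conditions: i-Bu2AlH (3 equiv), CH2Cl2, −78 °C
Reagents that add atoms: none
Why: Partial reduction of the hindered ester: the aldehyde-level aluminium acetal is captured by the neighbouring alkoxide as a six-membered cyclic lactolate, which should block over-reduction and give the lactol on work-up.

Step 16
Reactants: 25 lactol (as above); 26 4,4,5,5-tetramethyl-2-(2-methylbut-3-en-2-yl)-1,3,2-dioxaborolane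
Product: 27 1-[(1R,2R)-2-[(4E)-2-hydroxy-6-{2-methoxy-3-methyl-5-[tri(propan-2-yl)silyloxy]phenyl}-4-methylhex-4-en-1-yl]-1,2-dimethylcyclopentyl]-4-methylpent-3-en-1-ol (both carbinols as epimer mixtures)
Conditions: 26 (2 equiv), toluene, 60 °C; aq. NaHCO3 work-up
Reagents that add atoms: none
Why: Allylboration of the ring-opened hydroxy aldehyde through a six-membered chair transition state joins the unsubstituted terminal CH2 of the tertiary allylboronate to the aldehyde carbon with allylic transposition, giving the linear prenyl carbinol; the reagent is neutral and tolerates the free hydroxyl group, and the new carbinol centre is removed in step 17.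

Step 17
Reactants: 27 diol (as above)
Product: 28 1-[(1R,2R)-2-[(4E)-6-{2-methoxy-3-methyl-5-[tri(propan-2-yl)silyloxy]phenyl}-4-methyl-2-oxohex-4-en-1-yl]-1,2-dimethylcyclopentyl]-4-methylpent-3-en-1-one
Conditions: Dess–Martin periodinane (3 equiv), NaHCO3, CH2Cl2, 0 to 23 °C
Reagents that add atoms: none
Why: Dess–Martin oxidation of both homoallylic carbinols under buffered, non-basic conditions should give the two β,γ-unsaturated ketones without moving either trisubstituted alkene into conjugation.

Step 18
Reactants: 28 silyl-protected diketone (as above)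
Product: 29 1-[(1R,2R)-2-[(4E)-6-(5-hydroxy-2-methoxy-3-methylphenyl)-4-methyl-2-oxohex-4-en-1-yl]-1,2-dimethylcyclopentyl]-4-methylpent-3-en-1-one (target)
Conditions: Bu4NF, AcOH (1:1), THF, 0 °C
Reagents that add atoms: none
Why: Fluoride cleaves the aryl silyl ether, and acetic acid buffers the phenoxide so that neither β,γ-unsaturated ketone is enolised.

**Compound list**

1 | 2,3-dimethylmaleic anhydride | CC1=C(C)C(=O)OC1=O | starting material
2 | acetylene | C#C | starting material
3 | cis-1,5-dimethyl-3-oxabicyclo[3.2.0]hept-6-ene-2,4-dione (meso) | O1C(=O)[C@@]2(C)C=C[C@@]2(C)C1=O | intermediate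
4 | meso 1,5-dimethyl-3-oxatricyclo[3.3.0.0(6,8)]octane-2,4-dione | O1C(=O)[C@@]2(C)[C@H]3C[C@H]3[C@@]2(C)C1=O | intermediate
5 | cis-1,5-dimethyl-3-oxabicyclo[3.3.0]octane-2,4-dione (meso) | O1C(=O)[C@@]2(C)CCC[C@@]2(C)C1=O | intermediate
6 | (1S,2R)-2-(methoxycarbonyl)-1,2-dimethylcyclopentane-1-carboxylic acid | OC(=O)[C@@]1(C)CCC[C@@]1(C)C(=O)OC | intermediate
7 | methyl (1R,2S)-2-(chlorocarbonyl)-1,2-dimethylcyclopentane-1-carboxylate | ClC(=O)[C@@]1(C)CCC[C@@]1(C)C(=O)OC | intermediate
8 | methyl (1R,2S)-2-(2-diazoacetyl)-1,2-dimethylcyclopentane-1-carboxylate | [N-]=[N+]=CC(=O)[C@@]1(C)CCC[C@@]1(C)C(=O)OC | intermediate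
9 | methyl (1R,2R)-1,2-dimethyl-2-(2-oxoethenyl)cyclopentane-1-carboxylate (ketene) | O=C=C[C@@]1(C)CCC[C@@]1(C)C(=O)OC | intermediate
10 | methyl (1R,2R)-2-{2-[methoxy(methyl)amino]-2-oxoethyl}-1,2-dimethylcyclopentane-1-carboxylate | CON(C)C(=O)C[C@@]1(C)CCC[C@@]1(C)C(=O)OC | intermediate
11 | methyl (1R,2R)-1,2-dimethyl-2-(2-oxoethyl)cyclopentane-1-carboxylate | O=CC[C@@]1(C)CCC[C@@]1(C)C(=O)OC | intermediate
12 | 4-hydroxy-3-methylbenzaldehyde | Cc1cc(C=O)ccc1O | starting material
13 | 3-bromo-4-hydroxy-5-methylbenzaldehyde | Cc1cc(C=O)cc(Br)c1O | intermediate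
14 | 3-bromo-4-methoxy-5-methylbenzaldehyde | COc1c(C)cc(C=O)cc1Br | intermediate
15 | 3-bromo-4-methoxy-5-methylphenyl formate | COc1c(C)cc(OC=O)cc1Br | intermediate
16 | 3-bromo-4-methoxy-5-methylphenol | COc1c(C)cc(O)cc1Br | intermediate
17 | (3-bromo-4-methoxy-5-methylphenoxy)tri(propan-2-yl)silane | COc1c(C)cc(O[Si](C(C)C)(C(C)C)C(C)C)cc1Br | intermediate
18 | 2-methyl-2-vinyloxirane (isoprene monoxide, racemic) | CC1(C=C)CO1 | starting material
19 | {2-methoxy-3-methyl-5-[tri(propan-2-yl)silyloxy]phenyl}magnesium bromide | COc1c(C)cc(O[Si](C(C)C)(C(C)C)C(C)C)cc1[Mg]Br | intermediate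
20 | (2E)-4-{2-methoxy-3-methyl-5-[tri(propan-2-yl)silyloxy]phenyl}-2-methylbut-2-en-1-ol | COc1c(C)cc(O[Si](C(C)C)(C(C)C)C(C)C)cc1C/C=C(\C)CO | intermediate
21 | methanesulfonate of 20 | COc1c(C)cc(O[Si](C(C)C)(C(C)C)C(C)C)cc1C/C=C(\C)COS(C)(=O)=O | intermediate
22 | {3-[(2E)-4-chloro-3-methylbut-2-en-1-yl]-4-methoxy-5-methylphenoxy}tri(propan-2-yl)silane | COc1c(C)cc(O[Si](C(C)C)(C(C)C)C(C)C)cc1C/C=C(\C)CCl | intermediate
23 | allylbarium chloride from 22 (barium on the former CH2Cl carbon, E alkene) | COc1c(C)cc(O[Si](C(C)C)(C(C)C)C(C)C)cc1C/C=C(\C)C[Ba]Cl | intermediate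
24 | methyl (1R,2R)-2-[(4E)-2-hydroxy-6-{2-methoxy-3-methyl-5-[tri(propan-2-yl)silyloxy]phenyl}-4-methylhex-4-en-1-yl]-1,2-dimethylcyclopentane-1-carboxylate (carbinol epimers) | COc1c(C)cc(O[Si](C(C)C)(C(C)C)C(C)C)cc1C/C=C(\C)CC(O)C[C@@]1(C)CCC[C@@]1(C)C(=O)OC | intermediate
25 | (4aR,7aR)-3-[(2E)-4-{2-methoxy-3-methyl-5-[tri(propan-2-yl)silyloxy]phenyl}-2-methylbut-2-en-1-yl]-4a,7a-dimethyloctahydrocyclopenta[c]pyran-1-ol (lactol, epimers at C1 and C3) | COc1c(C)cc(O[Si](C(C)C)(C(C)C)C(C)C)cc1C/C=C(\C)CC1C[C@@]2(C)CCC[C@@]2(C)C(O)O1 | intermediate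
26 | 4,4,5,5-tetramethyl-2-(2-methylbut-3-en-2-yl)-1,3,2-dioxaborolane | CC(C)(C=C)B1OC(C)(C)C(C)(C)O1 | starting material
27 | 1-[(1R,2R)-2-[(4E)-2-hydroxy-6-{2-methoxy-3-methyl-5-[tri(propan-2-yl)silyloxy]phenyl}-4-methylhex-4-en-1-yl]-1,2-dimethylcyclopentyl]-4-methylpent-3-en-1-ol (carbinol epimers) | COc1c(C)cc(O[Si](C(C)C)(C(C)C)C(C)C)cc1C/C=C(\C)CC(O)C[C@@]1(C)CCC[C@@]1(C)C(O)CC=C(C)C | intermediate
28 | 1-[(1R,2R)-2-[(4E)-6-{2-methoxy-3-methyl-5-[tri(propan-2-yl)silyloxy]phenyl}-4-methyl-2-oxohex-4-en-1-yl]-1,2-dimethylcyclopentyl]-4-methylpent-3-en-1-one | COc1c(C)cc(O[Si](C(C)C)(C(C)C)C(C)C)cc1C/C=C(\C)CC(=O)C[C@@]1(C)CCC[C@@]1(C)C(=O)CC=C(C)C | intermediate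
29 | 1-[(1R,2R)-2-[(4E)-6-(5-hydroxy-2-methoxy-3-methylphenyl)-4-methyl-2-oxohex-4-en-1-yl]-1,2-dimethylcyclopentyl]-4-methylpent-3-en-1-one | COc1c(C)cc(O)cc1C/C=C(\C)CC(=O)C[C@@]1(C)CCC[C@@]1(C)C(=O)CC=C(C)C | target

**Summary**

Total step count: 18. Longest linear sequence: 12 steps (steps 1–7, then 14–18); the aryl side-chain branch is steps 8–13.

**Steps most likely to fail**

Step 16. The lactol may open too slowly and the aldehyde on the quaternary carbon may add too slowly, so that the tertiary boronate decomposes first. The fallback sets out from 24 and protects before reducing. The carbinol is silylated (Et3SiCl, imidazole, DMF) to the triethylsilyl ether F1. LiAlH4 in THF reduces the ester to the neopentyl alcohol F2. Dess–Martin oxidation gives the aldehyde F3, which can no longer close to a lactol. Prenylbarium chloride F4, made from 1-chloro-3-methylbut-2-ene and activated barium at −78 °C, adds at its α-carbon to give the prenyl carbinol F5. PPTS in MeOH removes the triethylsilyl group while the aryl triisopropylsilyl ether stays, and the route is rejoined at 27.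

Step 14. The allylbarium reagent may lose α-regioselectivity or E geometry, or homocouple during its formation. The fallback sets out from 22 and 11 and replaces direct organometallic addition by an allyl transfer. A zinc-mediated Barbier reaction of 22 with acetone (Zn, THF, aq. NH4Cl) gives the branched γ-adduct, the tertiary homoallylic alcohol F6. With catalytic Sn(OTf)2 in CH2Cl2, F6 and aldehyde 11 should form an oxocarbenium ion that rearranges by a 2-oxonia-Cope process through a chair, transferring the allyl unit with transposition to give the linear E homoallylic alcohol and releasing acetone. The route is rejoined at 24.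

Step 4. Alcoholysis of the hindered anhydride may be slow and may discriminate the two enantiotopic carbonyl groups incompletely. The fallback sets out from 5 and uses classical resolution. NaOMe in MeOH opens the anhydride without selectivity to the racemic hemiester F7. Crystallisation with enantiopure 1-phenylethylamine (whichever enantiomer gives the less soluble salt with 6) gives the diastereomerically pure ammonium salt F8. Acidification with aq. HCl returns the route at 6.

Further compounds
F1 | step 16 | triethylsilyl ether of 24 | COc1c(C)cc(O[Si](C(C)C)(C(C)C)C(C)C)cc1C/C=C(\C)CC(O[Si](CC)(CC)CC)C[C@@]1(C)CCC[C@@]1(C)C(=O)OC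
F2 | step 16 | [(1R,2R)-1,2-dimethyl-2-(chain with triethylsilyloxy group)cyclopentyl]methanol | COc1c(C)cc(O[Si](C(C)C)(C(C)C)C(C)C)cc1C/C=C(\C)CC(O[Si](CC)(CC)CC)C[C@@]1(C)CCC[C@@]1(C)CO
F3 | step 16 | (1R,2R)-1,2-dimethyl-2-(chain with triethylsilyloxy group)cyclopentane-1-carbaldehyde | COc1c(C)cc(O[Si](C(C)C)(C(C)C)C(C)C)cc1C/C=C(\C)CC(O[Si](CC)(CC)CC)C[C@@]1(C)CCC[C@@]1(C)C=O
F4 | step 16 | (3-methylbut-2-en-1-yl)barium chloride | CC(C)=CC[Ba]Cl
F5 | step 16 | mono-triethylsilyl ether of diol 27 (silyl group on the chain carbinol) | COc1c(C)cc(O[Si](C(C)C)(C(C)C)C(C)C)cc1C/C=C(\C)CC(O[Si](CC)(CC)CC)C[C@@]1(C)CCC[C@@]1(C)C(O)CC=C(C)C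
F6 | step 14 | 3-({2-methoxy-3-methyl-5-[tri(propan-2-yl)silyloxy]phenyl}methyl)-2,4-dimethylpent-4-en-2-ol | COc1c(C)cc(O[Si](C(C)C)(C(C)C)C(C)C)cc1CC(C(C)=C)C(C)(C)O
F7 | step 4 | racemic cis-2-(methoxycarbonyl)-1,2-dimethylcyclopentane-1-carboxylic acid | OC(=O)[C@@]1(C)CCC[C@@]1(C)C(=O)OC.OC(=O)[C@]1(C)CCC[C@]1(C)C(=O)OC
F8 | step 4 | 1-phenylethylammonium (1S,2R)-2-(methoxycarbonyl)-1,2-dimethylcyclopentane-1-carboxylate (configuration of the amine not encoded in the SMILES) | [O-]C(=O)[C@@]1(C)CCC[C@@]1(C)C(=O)OC.CC([NH3+])c1ccccc1
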